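# Betaethrin E: a synthesis that folds a triketo ester into ring A around a pre-formed ether oxygen

## The problem

Betaethrin E (27) is an achiral diaryl ether. Ring A carries the palmitoyloxymethyl carbon at C1, OMe at C3, a free OH at C5 and the ether oxygen at C6; ring B carries the ether oxygen at C1', a methyl at C3', a free OH at C5' and CO2Me at C6'. There is no stereocentre, so nothing can be relayed and the whole task is one of regiochemistry and chemoselectivity. The ether oxygen sits between two ortho substituents on ring A and next to an ester on ring B, and both rings are electron-rich, so an aryl–oxygen coupling would be hindered and electronically mismatched. The ring-A oxygens at C3 and C5 must end up different (methyl ether and free phenol), and the two carboxyl-derived carbons must end at different oxidation levels (benzylic ester on ring A, methyl benzoate on ring B). The benzylic palmitate tolerates neither hydroxide, alkoxide, hydride, organolithium reagents nor hydrogenolysis, so it has to arrive late and the last deprotection has to be mild and non-basic. The feature that opens the route is that C1 (carbon), C3–O, C5–O and C6–O of ring A repeat the alternating pattern of a 2,4,6-trioxoheptanoate chain. The terminal methylene of that chain (the future C6) can receive the ring-B oxygen by plain SN2 alkylation before ring A exists.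

## Retrosynthesis

**Endgame, 27 back to 24 and 25.** The two O–CH2OMe acetal bonds are cut last and the benzylic O–acyl bond just before them, leading through bis-MOM palmitate 26 to hydroxy ester 24 and palmitoyl chloride 25. Acylating a free triol would pit two phenols against the primary alcohol, so both phenols stay masked until the fatty ester is in place. MOM is chosen over benzyl because its removal needs neither hydrogen (which would cleave the benzylic ester) nor base. The forward reaction must cleave two aryl acetals without ionising or transesterifying the benzylic palmitate.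

**Ring-B carboxyl and ring-A alcohol, 24 back to 20.** The C6'–CO2Me bond is cut back to C6'–Br, and the ring-A CH2OH is taken back to a methyl ester. This gives acid 23, bromo alcohol 21 and bromo ester 20. Two methyl esters in one molecule could not be told apart by a hydride, so keeping the ring-B carboxyl as a bromine until the ring-A ester is reduced makes that ester the only one present. Carbonylation of the di-ortho-substituted bromide was judged less reliable than bromine–lithium exchange. The forward sequence asks for exchange in the presence of a lithium alkoxide, capture by CO2 and O-methylation of the carboxylate only.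

**Differentiating the ring-A phenols, 20 back to 17.** The C3 O–Me and C5 O–MOM bonds are cut to reach resorcinol 17. Direct monomethylation of 17 is not trusted. The C5–OH is ortho to the aryloxy group and is therefore the more acidic phenol, while the C3–OH is the less hindered one, so for a small electrophile such as MeI the two effects oppose each other. A bulky silyl chloride under neutral imidazole conditions responds to sterics alone, so C3–OH is first marked as its triisopropylsilyl ether (18). C5–OH is then capped with MOM (19), and the silyl ether is exchanged for methyl in one flask with fluoride and MeI (20). This costs one step more than direct methylation and buys a defined regiochemistry.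

**Key disconnection, 17 back to 15.** The C1–C6 bond of ring A is cut and the ring unfolds into methyl 7-aryloxy-2,4,6-trioxoheptanoate 15. Compared with cutting the aryl–oxygen bond, this removes the hindered coupling altogether: the oxygen is already attached to an sp3 carbon and the ring grows around it. The precursor is an acyclic chain with no stereochemistry and no regiochemical ambiguity in its connectivity. The forward reaction is an intramolecular aldol of the aryloxy-bearing methylene onto the keto group next to the ester, followed by dehydration and enolisation. Ring B must carry bromine and not an ester at C6', because an ortho ester would be attacked by the same carbanion to give a benzofuranone.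

**Chain assembly, 15 back to 8 and 12.** The bond between the future C4 and C5 is cut, giving aryloxyacetic acid 8 (used as its chloride 13) and the bis-silyl dienol ether 12 of methyl 2,4-dioxopentanoate 9, made by way of mono-silyl ether 10. The neighbouring cut at C1–C2 (dianion of an aryloxy diketone plus dimethyl oxalate) was rejected. In such a diketone the aryloxy-bearing methylene is the more acidic terminal position, so the oxalyl group would go to the wrong end. The chosen cut fixes the regiochemistry by construction and asks only for C-acylation of the diene at its terminal carbon.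

**Ring-B piece, 8 back to orcinol 1.** The O–CH2 bond is cut to phenol 5 and methyl bromoacetate 6 (by way of ester 7), and the C–Br bond is cut to bis-MOM ether 2 of orcinol 1 by way of bromide 4. Electrophilic bromination of orcinol ethers does not go between the oxygens, so directed lithiation at that doubly activated site is the way in. The symmetric bromide 4 is then desymmetrised by removing one MOM group. This early step on inexpensive material is statistical and is accepted as such.

## Roads not taken

**Alternative 1:** aryne three-component coupling. The cut removes the O–C1' bond and the C6'–carboxyl bond of ring B together. In the forward step CsF releases the aryne from silyl triflate A3 under CO2. The caesium phenoxide of the complete ring-A phenol A2 adds at C1', distal to the MOM-oxy group, and the aryl anion at C6' is trapped by CO2 to give acid A1.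

- Merits: it is the most convergent plan. Ring B arrives at the carboxyl level with no bromine placeholder and no organolithium step, and A1 is only about four steps from the target.
- Weak points: the nucleophile is a 2,6-disubstituted phenoxide, which under CO2 is partly stored as its carbonate. The aryl anion can be protonated before it is carboxylated, giving the ether without the carboxyl. Both partners need their own syntheses, and A2 in particular is a benzene with three different oxygens whose differentiation is simply moved elsewhere.
- Comparison: if the coupling worked with this hindered phenoxide, this road would be shorter and more convergent than the chosen one. The chosen plan sets against it that every bond is made by SN2 alkylation, enolate acylation or an intramolecular aldol, and that the substitution pattern of ring A comes from the chain without a separately built tetrasubstituted phenol.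

**Alternative 2:** Danheiser benzannulation. The cut removes four ring-A bonds (C1–C2, C2–C3, C4–C5, C5–C6). In the forward step, irradiation of unsaturated diazoketone A5 (drawn as the E enol ether) with methoxyacetylene A6 triggers Wolff rearrangement to an aryloxy vinylketene. A two-plus-two cycloaddition, four-electron ring opening and six-electron closure on heating then give phenol A4.

- Merits: A4 has the C3 oxygen as OMe and the C5 oxygen as a free phenol from the start, which is exactly the distinction the chosen route spends three steps on. Ring B carries its ester throughout, so no bromine and no lithiation are needed.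
- Weak points: A5 is a sensitive beta-aryloxy enone diazoketone. Its preparation requires adding a hindered, hydrogen-bonded salicylate phenol to an enone or ynone with control of geometry, then diazo transfer. The aryloxy group on the ketene terminus is expected to slow the final closure. A6 is volatile and unstable and must be made fresh. The photolysis has to be run in the presence of two aryl chromophores.
- Comparison: in regiochemical economy on ring A this road is better than the chosen one. The chosen plan offers thermal, scalable steps with commercial reagents and a ring closure whose regiochemistry is fixed by chain connectivity.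

**Alternative 3:** vinylogous Dieckmann closure of ring B. The cut is the C4'–C5' bond. In the forward step KN(SiMe3)2 deprotonates a terminal methyl of dienyl malonate A8. The extended enolate attacks one malonate ester carbonyl, and loss of methoxide and tautomerisation give salicylate A7.

- Merits: ring B is delivered directly as the methyl ester with its free phenol, which is the functionality of the target. The endgame (desilylation, acylation, MOM removal) is about three steps.
- Weak points: A8 is a tetrasubstituted push–pull alkene that has to be made by addition–elimination of the hindered phenoxide of A2 at a crowded sp2 carbon. The amide base can also attack the malonate esters. The road again needs the complete ring-A phenol A2, with its own multistep, regiocontrolled synthesis.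
- Comparison: the endgame is shorter than in the chosen plan, and ring B needs no placeholder, which is a real advantage. The chosen plan sets against it that the ether oxygen is attached at an unhindered methylene and that ring A never has to be made as a free-standing, fully differentiated phenol.

Key step: step 9

## Remarks on the chemistry

- Ring-A atoms carry the numbers of the target (C1 carbon substituent, C3 OMe, C5 OH, C6 ether oxygen), and ring-B atoms are primed. Chain carbons of 15 are referred to by the ring-A numbers they become (C1 = keto carbon next to the ester, C6 = aryloxy-bearing methylene).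
- Silyl enol ethers 10–14 are drawn as the Z isomers expected from the chelated enol. Their geometry, and which oxygen is silylated first in step 6, have no consequence because both enol ethers are hydrolysed in step 8.

## Route

Step 1
Reactants: 1 orcinol (5-methylbenzene-1,3-diol)
Product: 2 1,3-bis(methoxymethoxy)-5-methylbenzene
Conditions: NaH, MOMCl, DMF, 0 °C → rt
Reagents that add atoms: chloromethyl methyl ether, COCCl
Why: Williamson-type O-alkylation of both phenoxides; the MOM ethers are the cooperative ortho-directing groups needed in step 2.

Step 2
Reactants: 2 1,3-bis(methoxymethoxy)-5-methylbenzene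
Product: 4 2-bromo-1,3-bis(methoxymethoxy)-5-methylbenzene, via aryllithium 3 (not isolated)
Conditions: n-BuLi, THF, 0 °C; BrCCl2CCl2Br, −78 °C → rt
Reagents that add atoms: n-butyllithium, CCCC[Li] (lithium of 3); 1,2-dibromo-1,1,2,2-tetrachloroethane, BrC(Cl)(Cl)C(Cl)(Cl)Br
Why: Directed ortho-metalation at the position between two MOM-oxy groups, then bromine transfer to the aryllithium; electrophilic bromination would not reach this position.

Step 3
Reactants: 4 2-bromo-1,3-bis(methoxymethoxy)-5-methylbenzene
Product: 5 2-bromo-3-(methoxymethoxy)-5-methylphenol
Conditions: HCl (cat.), MeOH, 0 °C → rt, stopped near half conversion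
Reagents that add atoms: none
Why: Acid-catalysed acetal methanolysis of one of two equivalent MOM ethers; the step is statistical, and recovered 4 and over-cleaved diol (after re-protection) are recycled.

Step 4
Reactants: 5 2-bromo-3-(methoxymethoxy)-5-methylphenol; 6 methyl bromoacetate
Product: 7 methyl 2-[2-bromo-3-(methoxymethoxy)-5-methylphenoxy]acetate
Conditions: K2CO3, acetone, reflux
Reagents that add atoms: none
Why: Williamson ether synthesis (SN2 of the phenoxide on an alpha-bromo ester); the future diaryl ether oxygen is joined here to an unhindered sp3 carbon.

Step 5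
Reactants: 7 methyl 2-[2-bromo-3-(methoxymethoxy)-5-methylphenoxy]acetate
Product: 8 2-[2-bromo-3-(methoxymethoxy)-5-methylphenoxy]acetic acid
Conditions: LiOH, THF–H2O, 0 °C → rt; 1 M HCl to pH 4, 0 °C
Reagents that add atoms: lithium hydroxide, [Li+].[OH-]
Why: Ester saponification; the aryl bromide and MOM ether are inert to hydroxide, and the cold, brief acidification to pH 4 spares the acetal.

Step 6
Reactants: 9 methyl 2,4-dioxopentanoate
Product: 10 methyl (2Z)-4-oxo-2-[(trimethylsilyl)oxy]pent-2-enoate
Conditions: Me3SiCl, Et3N, Et2O, rt
Reagents that add atoms: chlorotrimethylsilane, C[Si](C)(C)Cl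
Why: O-silylation of the strongly enolised diketo ester, the usual first stage in making a 1,3-bis(silyl enol ether).

Step 7
Reactants: 10 methyl (2Z)-4-oxo-2-[(trimethylsilyl)oxy]pent-2-enoate
Product: 12 methyl (2Z)-2,4-bis[(trimethylsilyl)oxy]penta-2,4-dienoate, via lithium dienolate 11 (not isolated)
Conditions: LiN(i-Pr)2, THF, −78 °C; Me3SiCl, −78 → 0 °C
Reagents that add atoms: lithium diisopropylamide, CC(C)N([Li])C(C)C (lithium of 11); chlorotrimethylsilane, C[Si](C)(C)Cl
Why: Kinetic deprotonation of the methyl ketone and O-silylation, the standard second stage of 1,3-bis(silyl enol ether) synthesis; the diene is used without chromatography.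

Step 8
Reactants: 8 2-[2-bromo-3-(methoxymethoxy)-5-methylphenoxy]acetic acid; 12 methyl (2Z)-2,4-bis[(trimethylsilyl)oxy]penta-2,4-dienoate
Product: 15 methyl 7-[2-bromo-3-(methoxymethoxy)-5-methylphenoxy]-2,4,6-trioxoheptanoate, via acyl chloride 13 (not isolated), via silyl enol ether adduct 14 (not isolated)
Conditions: 1-chloro-N,N,2-trimethylprop-1-en-1-amine, CH2Cl2, 0 °C → rt; then 12, CH2Cl2, −78 → 20 °C; aq. NH4Cl
Reagents that add atoms: 1-chloro-N,N,2-trimethylprop-1-en-1-amine, CC(C)=C(Cl)N(C)C (chlorine of 13)
Why: The alpha-chloroenamine makes the acid chloride without releasing HCl, which protects the MOM ether. Mukaiyama-type C-acylation of a 1,3-bis(silyl enol ether) at its terminal carbon is the known route to 1,3,5-tricarbonyl chains, and it fixes the C4–C5 bond without any enolate regiochemistry to control.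

Step 9
Reactants: 15 methyl 7-[2-bromo-3-(methoxymethoxy)-5-methylphenoxy]-2,4,6-trioxoheptanoate
Product: 17 methyl 2-[2-bromo-3-(methoxymethoxy)-5-methylphenoxy]-3,5-dihydroxybenzoate, via cyclic aldol adduct 16 (not isolated)
Conditions: K2CO3, MeOH (dry), Ar, 0 → 40 °C; AcOH to pH 5
Reagents that add atoms: none
Why: Base equilibrates the enolates of 15; the minor enolate at C6, whose proton is acidified by the C5 ketone and further by the aryloxy group (alpha-aryloxy ketones are more acidic than their parents by a few pK units), adds to the C1 keto group, the most electrophilic carbonyl because it belongs to an alpha-keto ester, and gives carbinol 16. E1cB loss of water and enolisation of the C3 and C5 ketones then give the aromatic ring, which makes the sequence irreversible. The closest known reaction type is the biomimetic aldol cyclisation of 2,4,6-triketones and triketo esters to resorcinols. The ring closes in a 6-(enolendo)-exo-trig mode, because the enolate C5=C6 bond lies inside the new ring, and this mode is favoured for six-membered rings. No stereocentre remains: the two centres of 16 form without control and are erased on aromatisation. The selectivity needed is among folding modes: the ester end has no enolisable carbon beyond C1, so C6 onto C1 is the only C–C closure that gives a six-membered carbocycle; O-cyclisation to the 4-pyranone is reversible under base; and in dry methanol the alpha,gamma-diketo ester rests as the same enolate that a Claisen condensation with oxalate produces, so the loss of oxalate that aqueous hydroxide would cause is not expected. Bromine at C6' in place of the eventual ester removes the one electrophile that the same carbanion could attack to give a benzofuranone.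

Step 10
Reactants: 17 methyl 2-[2-bromo-3-(methoxymethoxy)-5-methylphenoxy]-3,5-dihydroxybenzoate
Product: 18 methyl 2-[2-bromo-3-(methoxymethoxy)-5-methylphenoxy]-3-hydroxy-5-[(triisopropylsilyl)oxy]benzoate
Conditions: i-Pr3SiCl (1.05 equiv), imidazole, DMF, −20 → 0 °C
Reagents that add atoms: chlorotriisopropylsilane, CC(C)[Si](Cl)(C(C)C)C(C)C
Why: Sterically controlled O-silylation: the phenol para to the ether oxygen (ring-A C3) has two free ortho positions, whereas the other is shielded by the twisted ortho-bromoaryloxy group, and the bulky silyl chloride under neutral conditions follows sterics and not acidity.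

Step 11
Reactants: 18 methyl 2-[2-bromo-3-(methoxymethoxy)-5-methylphenoxy]-3-hydroxy-5-[(triisopropylsilyl)oxy]benzoate
Product: 19 methyl 2-[2-bromo-3-(methoxymethoxy)-5-methylphenoxy]-3-(methoxymethoxy)-5-[(triisopropylsilyl)oxy]benzoate
Conditions: MOMCl, i-Pr2NEt, CH2Cl2, 0 °C → rt
Reagents that add atoms: chloromethyl methyl ether, COCCl
Why: O-alkylation of the remaining phenol with a small, reactive electrophile under amine base, conditions that leave the aryl silyl ether in place.

Step 12
Reactants: 19 methyl 2-[2-bromo-3-(methoxymethoxy)-5-methylphenoxy]-3-(methoxymethoxy)-5-[(triisopropylsilyl)oxy]benzoate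
Product: 20 methyl 2-[2-bromo-3-(methoxymethoxy)-5-methylphenoxy]-5-methoxy-3-(methoxymethoxy)benzoate
Conditions: CsF, MeI, DMF, rt
Reagents that add atoms: iodomethane, CI
Why: Fluoride cleaves the aryl silyl ether and the caesium phenoxide released is O-methylated in the same flask (one-pot desilylation–alkylation); the ester and acetals are untouched.

Step 13
Reactants: 20 methyl 2-[2-bromo-3-(methoxymethoxy)-5-methylphenoxy]-5-methoxy-3-(methoxymethoxy)benzoate
Product: 21 {2-[2-bromo-3-(methoxymethoxy)-5-methylphenoxy]-5-methoxy-3-(methoxymethoxy)phenyl}methanol
Conditions: i-Bu2AlH, CH2Cl2, −78 → 0 °C; aq. KNaC4H4O6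
Reagents that add atoms: none
Why: Hydride reduction of the only ester in the molecule to the benzylic alcohol; the aryl bromide and the acetals are inert to the aluminium hydride at this temperature.

Step 14
Reactants: 21 {2-[2-bromo-3-(methoxymethoxy)-5-methylphenoxy]-5-methoxy-3-(methoxymethoxy)phenyl}methanol
Product: 23 2-[2-(hydroxymethyl)-4-methoxy-6-(methoxymethoxy)phenoxy]-6-(methoxymethoxy)-4-methylbenzoic acid, via dilithio species 22 (not isolated)
Conditions: n-BuLi (1.05 equiv), THF, −78 °C; t-BuLi (2.1 equiv), −78 °C; CO2, −78 → 0 °C; 1 M HCl to pH 4, 0 °C
Reagents that add atoms: n-butyllithium, CCCC[Li], and tert-butyllithium, CC(C)(C)[Li] (lithium of 22); carbon dioxide, O=C=O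
Why: The alcohol is first converted to its lithium alkoxide, then bromine–lithium exchange gives an aryllithium stabilised by the two flanking oxygens, which is carboxylated; any alkyl carbonate formed at the alkoxide loses CO2 on work-up.

Step 15
Reactants: 23 2-[2-(hydroxymethyl)-4-methoxy-6-(methoxymethoxy)phenoxy]-6-(methoxymethoxy)-4-methylbenzoic acid
Product: 24 methyl 2-[2-(hydroxymethyl)-4-methoxy-6-(methoxymethoxy)phenoxy]-6-(methoxymethoxy)-4-methylbenzoate
Conditions: MeI, KHCO3, DMF, rt
Reagents that add atoms: iodomethane, CI
Why: SN2 O-alkylation of the carboxylate, which is insensitive to the crowding around the acyl carbon; hydrogencarbonate is too weak a base to deprotonate the alcohol, so only the acid is methylated.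

Step 16
Reactants: 24 methyl 2-[2-(hydroxymethyl)-4-methoxy-6-(methoxymethoxy)phenoxy]-6-(methoxymethoxy)-4-methylbenzoate; 25 palmitoyl chloride (hexadecanoyl chloride)
Product: 26 methyl 2-{2-[(hexadecanoyloxy)methyl]-4-methoxy-6-(methoxymethoxy)phenoxy}-6-(methoxymethoxy)-4-methylbenzoate
Conditions: Et3N, 4-(dimethylamino)pyridine (cat.), CH2Cl2, 0 °C → rt
Reagents that add atoms: none
Why: Nucleophile-catalysed acylation of the only free hydroxyl group; both phenols are masked, so no selectivity between O-nucleophiles is required.

Step 17
Reactants: 26 methyl 2-{2-[(hexadecanoyloxy)methyl]-4-methoxy-6-(methoxymethoxy)phenoxy}-6-(methoxymethoxy)-4-methylbenzoate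
Product: 27 betaethrin E, methyl 2-{2-[(hexadecanoyloxy)methyl]-6-hydroxy-4-methoxyphenoxy}-6-hydroxy-4-methylbenzoate
Conditions: ZnBr2, n-PrSH, CH2Cl2, 0 °C → rt
Reagents that add atoms: none
Why: Lewis-acid-assisted thiolysis of the two MOM acetals; the thiol captures the methoxymethyl unit, and the aprotic, non-basic medium should leave the benzylic palmitate and the methyl ester intact.

## Compound list

1 | orcinol (5-methylbenzene-1,3-diol) | Cc1cc(O)cc(O)c1 | starting material
2 | 1,3-bis(methoxymethoxy)-5-methylbenzene | Cc1cc(OCOC)cc(OCOC)c1 | intermediate
3 | [2,6-bis(methoxymethoxy)-4-methylphenyl]lithium | [Li]c1c(OCOC)cc(C)cc1OCOC | intermediate (not isolated)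
4 | 2-bromo-1,3-bis(methoxymethoxy)-5-methylbenzene | Cc1cc(OCOC)c(Br)c(OCOC)c1 | intermediate
5 | 2-bromo-3-(methoxymethoxy)-5-methylphenol | Cc1cc(O)c(Br)c(OCOC)c1 | intermediate
6 | methyl bromoacetate | COC(=O)CBr | starting material
7 | methyl 2-[2-bromo-3-(methoxymethoxy)-5-methylphenoxy]acetate | COC(=O)COc1cc(C)cc(OCOC)c1Br | intermediate
8 | 2-[2-bromo-3-(methoxymethoxy)-5-methylphenoxy]acetic acid | OC(=O)COc1cc(C)cc(OCOC)c1Br | intermediate
9 | methyl 2,4-dioxopentanoate | CC(=O)CC(=O)C(=O)OC | starting material
10 | methyl (2Z)-4-oxo-2-[(trimethylsilyl)oxy]pent-2-enoate | COC(=O)/C(O[Si](C)(C)C)=C/C(C)=O | intermediate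
11 | lithium (3Z)-5-methoxy-5-oxo-4-[(trimethylsilyl)oxy]penta-1,3-dien-2-olate | COC(=O)/C(O[Si](C)(C)C)=C/C(=C)O[Li] | intermediate (not isolated)
12 | methyl (2Z)-2,4-bis[(trimethylsilyl)oxy]penta-2,4-dienoate | COC(=O)/C(O[Si](C)(C)C)=C/C(=C)O[Si](C)(C)C | intermediate
13 | 2-[2-bromo-3-(methoxymethoxy)-5-methylphenoxy]acetyl chloride | ClC(=O)COc1cc(C)cc(OCOC)c1Br | intermediate (not isolated)
14 | methyl (2Z)-7-[2-bromo-3-(methoxymethoxy)-5-methylphenoxy]-4,6-dioxo-2-[(trimethylsilyl)oxy]hept-2-enoate | COC(=O)/C(O[Si](C)(C)C)=C/C(=O)CC(=O)COc1cc(C)cc(OCOC)c1Br | intermediate (not isolated)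
15 | methyl 7-[2-bromo-3-(methoxymethoxy)-5-methylphenoxy]-2,4,6-trioxoheptanoate (drawn as the triketo tautomer) | COC(=O)C(=O)CC(=O)CC(=O)COc1cc(C)cc(OCOC)c1Br | intermediate
16 | methyl 2-[2-bromo-3-(methoxymethoxy)-5-methylphenoxy]-1-hydroxy-3,5-dioxocyclohexane-1-carboxylate (mixture of diastereomers, both centres lost on aromatisation) | COC(=O)C1(O)CC(=O)CC(=O)C1Oc1cc(C)cc(OCOC)c1Br | intermediate (not isolated)
17 | methyl 2-[2-bromo-3-(methoxymethoxy)-5-methylphenoxy]-3,5-dihydroxybenzoate | COC(=O)c1cc(O)cc(O)c1Oc1cc(C)cc(OCOC)c1Br | intermediate
18 | methyl 2-[2-bromo-3-(methoxymethoxy)-5-methylphenoxy]-3-hydroxy-5-[(triisopropylsilyl)oxy]benzoate | COC(=O)c1cc(O[Si](C(C)C)(C(C)C)C(C)C)cc(O)c1Oc1cc(C)cc(OCOC)c1Br | intermediate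
19 | methyl 2-[2-bromo-3-(methoxymethoxy)-5-methylphenoxy]-3-(methoxymethoxy)-5-[(triisopropylsilyl)oxy]benzoate | COC(=O)c1cc(O[Si](C(C)C)(C(C)C)C(C)C)cc(OCOC)c1Oc1cc(C)cc(OCOC)c1Br | intermediate
20 | methyl 2-[2-bromo-3-(methoxymethoxy)-5-methylphenoxy]-5-methoxy-3-(methoxymethoxy)benzoate | COC(=O)c1cc(OC)cc(OCOC)c1Oc1cc(C)cc(OCOC)c1Br | intermediate
21 | {2-[2-bromo-3-(methoxymethoxy)-5-methylphenoxy]-5-methoxy-3-(methoxymethoxy)phenyl}methanol | OCc1cc(OC)cc(OCOC)c1Oc1cc(C)cc(OCOC)c1Br | intermediate
22 | lithium alkoxide of 21 with lithium in place of bromine at C6' | [Li]OCc1cc(OC)cc(OCOC)c1Oc1cc(C)cc(OCOC)c1[Li] | intermediate (not isolated)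
23 | 2-[2-(hydroxymethyl)-4-methoxy-6-(methoxymethoxy)phenoxy]-6-(methoxymethoxy)-4-methylbenzoic acid | OCc1cc(OC)cc(OCOC)c1Oc1cc(C)cc(OCOC)c1C(=O)O | intermediate
24 | methyl 2-[2-(hydroxymethyl)-4-methoxy-6-(methoxymethoxy)phenoxy]-6-(methoxymethoxy)-4-methylbenzoate | OCc1cc(OC)cc(OCOC)c1Oc1cc(C)cc(OCOC)c1C(=O)OC | intermediate
25 | palmitoyl chloride (hexadecanoyl chloride) | CCCCCCCCCCCCCCCC(=O)Cl | starting material
26 | methyl 2-{2-[(hexadecanoyloxy)methyl]-4-methoxy-6-(methoxymethoxy)phenoxy}-6-(methoxymethoxy)-4-methylbenzoate | CCCCCCCCCCCCCCCC(=O)OCc1cc(OC)cc(OCOC)c1Oc1cc(C)cc(OCOC)c1C(=O)OC | intermediate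
27 | betaethrin E, methyl 2-{2-[(hexadecanoyloxy)methyl]-6-hydroxy-4-methoxyphenoxy}-6-hydroxy-4-methylbenzoate | CCCCCCCCCCCCCCCC(=O)OCc1cc(OC)cc(O)c1Oc1cc(C)cc(O)c1C(=O)OC | target

## Step count and risk

Total: 17 steps. Longest linear sequence: 15 steps (steps 1–5 and 8–17). Steps 6 and 7 are a two-step side branch to diene 12.

**Step 9 (key step).** The chain may rest as the stabilised enolate spanning C1 to C3, so that the C1 carbonyl is masked and closure is slow. Reversible O-cyclisation to the 4-pyranone or methanolytic cleavage of the chain could then compete. The fallback changes the ring construction from folding of a linear chain to a three-plus-three annulation. From phenol 5, alkylation with chloroacetone (K2CO3, acetone) gives 1-[2-bromo-3-(methoxymethoxy)-5-methylphenoxy]propan-2-one F1. Under NaOMe in MeOH its more acidic, aryloxy-bearing carbon adds to dimethyl but-2-ynedioate to give the Michael adduct dimethyl (2E)-2-{1-[2-bromo-3-(methoxymethoxy)-5-methylphenoxy]-2-oxopropyl}but-2-enedioate F2. Its methyl ketone enolate then closes onto the distal ester (Claisen) and aromatises, rejoining the route at 17. This reserve is shorter, but its regiochemistry depends on which enolate carbon adds first and on C- versus O-acylation. The linear chain settles both by connectivity, which is why the annulation is held back.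

**Step 8.** Diene 12 carries an ester on the diene and is less nucleophilic than ester-derived bis-silyl dienes. Acylation may therefore be sluggish without a Lewis acid, which the MOM ether would not tolerate. The diene may also hydrolyse on handling, and acidic work-up could drain 15 into its pyranone. The fallback replaces the silyl diene by a dianion. From 9, two equivalents of LiN(i-Pr)2 (THF, −78 °C) give the dilithium dienediolate of methyl 2,4-dioxopentanoate F3. Its terminal carbon is acylated by ester 7 in a Claisen condensation, with excess dianion because the product is acidic. Mild acid work-up returns the route at 15, bypassing 8 and 10–14.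

**Step 10.** Discrimination between the two phenols may be insufficient, since the hindered phenol is the more acidic one and could be silylated competitively, and bis-silylation is possible. The fallback inverts the order and the control element, from sterics to acidity. From 17, one equivalent of NaH forms mainly the monophenoxide ortho to the aryloxy group, and MOMCl gives methyl 2-[2-bromo-3-(methoxymethoxy)-5-methylphenoxy]-5-hydroxy-3-(methoxymethoxy)benzoate F4, which is separated from its regioisomer. Methylation (MeI, K2CO3, acetone) returns the route at 20.

**Step 14.** The alkoxide-bearing aryllithium may aggregate or be protonated before carboxylation, returning the debrominated ether, and the free acid next to a MOM ether may lose that acetal on standing. The fallback protects the alcohol and changes the electrophile. From 21, t-BuMe2SiCl and imidazole give tert-butyl({2-[2-bromo-3-(methoxymethoxy)-5-methylphenoxy]-5-methoxy-3-(methoxymethoxy)phenyl}methoxy)dimethylsilane F5. Exchange with t-BuLi gives the corresponding aryllithium F6, and methyl chloroformate gives methyl 2-[2-({[tert-butyl(dimethyl)silyl]oxy}methyl)-4-methoxy-6-(methoxymethoxy)phenoxy]-6-(methoxymethoxy)-4-methylbenzoate F7. Bu4NF then returns the route at 24.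

**Step 17.** The Lewis acid may activate the benzylic palmitate towards ionisation and thiolysis. The MOM ether beside the ester may cleave incompletely, and an untrapped methoxymethyl cation could alkylate the electron-rich rings. The fallback moves the deprotection ahead of the acylation and takes the selectivity from an enzyme. From 24, HCl in MeOH removes both acetals (the methyl ester is degenerate in methanol) to give methyl 2-hydroxy-6-[2-hydroxy-6-(hydroxymethyl)-4-methoxyphenoxy]-4-methylbenzoate F8. Vinyl hexadecanoate with immobilised Candida antarctica lipase B then acylates the primary alcohol in preference to the phenols and gives 27 directly.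

**Step 3.** Over-cleavage to the diol and the statistical distribution limit the mass throughput of this early step. The fallback desymmetrises at the alkylation stage instead. From 4, complete methanolysis (HCl, MeOH) gives 2-bromo-5-methylbenzene-1,3-diol F9. Mono-alkylation with 6, using an excess of the recoverable diol (K2CO3, acetone), gives methyl 2-(2-bromo-3-hydroxy-5-methylphenoxy)acetate F10. MOMCl with i-Pr2NEt returns the route at 7.

## Further compounds

F1 | step 9 | 1-[2-bromo-3-(methoxymethoxy)-5-methylphenoxy]propan-2-one | CC(=O)COc1cc(C)cc(OCOC)c1Br
F2 | step 9 | dimethyl (2E)-2-{1-[2-bromo-3-(methoxymethoxy)-5-methylphenoxy]-2-oxopropyl}but-2-enedioate (racemic) | COC(=O)/C=C(/C(=O)OC)C(Oc1cc(C)cc(OCOC)c1Br)C(C)=O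
F3 | step 8 | dilithium (3Z)-5-methoxy-5-oxopenta-1,3-diene-2,4-diolate | COC(=O)/C(O[Li])=C/C(=C)O[Li]
F4 | step 10 | methyl 2-[2-bromo-3-(methoxymethoxy)-5-methylphenoxy]-5-hydroxy-3-(methoxymethoxy)benzoate | COC(=O)c1cc(O)cc(OCOC)c1Oc1cc(C)cc(OCOC)c1Br
F5 | step 14 | tert-butyl({2-[2-bromo-3-(methoxymethoxy)-5-methylphenoxy]-5-methoxy-3-(methoxymethoxy)phenyl}methoxy)dimethylsilane | CC(C)(C)[Si](C)(C)OCc1cc(OC)cc(OCOC)c1Oc1cc(C)cc(OCOC)c1Br
F6 | step 14 | {2-[2-({[tert-butyl(dimethyl)silyl]oxy}methyl)-4-methoxy-6-(methoxymethoxy)phenoxy]-6-(methoxymethoxy)-4-methylphenyl}lithium | [Li]c1c(OCOC)cc(C)cc1Oc1c(OCOC)cc(OC)cc1CO[Si](C)(C)C(C)(C)C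
F7 | step 14 | methyl 2-[2-({[tert-butyl(dimethyl)silyl]oxy}methyl)-4-methoxy-6-(methoxymethoxy)phenoxy]-6-(methoxymethoxy)-4-methylbenzoate | COC(=O)c1c(OCOC)cc(C)cc1Oc1c(OCOC)cc(OC)cc1CO[Si](C)(C)C(C)(C)C
F8 | step 17 | methyl 2-hydroxy-6-[2-hydroxy-6-(hydroxymethyl)-4-methoxyphenoxy]-4-methylbenzoate | COC(=O)c1c(O)cc(C)cc1Oc1c(O)cc(OC)cc1CO
F9 | step 3 | 2-bromo-5-methylbenzene-1,3-diol | Cc1cc(O)c(Br)c(O)c1
F10 | step 3 | methyl 2-(2-bromo-3-hydroxy-5-methylphenoxy)acetate | COC(=O)COc1cc(C)cc(O)c1Br
A1 | alternative 1 | 2-[4-methoxy-2-(methoxymethoxy)-6-({[tri(propan-2-yl)silyl]oxy}methyl)phenoxy]-6-(methoxymethoxy)-4-methylbenzoic acid | OC(=O)c1c(OCOC)cc(C)cc1Oc1c(OCOC)cc(OC)cc1CO[Si](C(C)C)(C(C)C)C(C)C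
A2 | alternative 1 | 4-methoxy-2-(methoxymethoxy)-6-({[tri(propan-2-yl)silyl]oxy}methyl)phenol | Oc1c(OCOC)cc(OC)cc1CO[Si](C(C)C)(C(C)C)C(C)C
A3 | alternative 1 | 3-(methoxymethoxy)-5-methyl-2-(trimethylsilyl)phenyl trifluoromethanesulfonate | Cc1cc(OCOC)c([Si](C)(C)C)c(OS(=O)(=O)C(F)(F)F)c1
A4 | alternative 2 | methyl 2-[2-({[tert-butyl(dimethyl)silyl]oxy}methyl)-6-hydroxy-4-methoxyphenoxy]-6-(methoxymethoxy)-4-methylbenzoate | COC(=O)c1c(OCOC)cc(C)cc1Oc1c(O)cc(OC)cc1CO[Si](C)(C)C(C)(C)C
A5 | alternative 2 | methyl 2-{[(1E)-2-({[tert-butyl(dimethyl)silyl]oxy}methyl)-4-diazo-3-oxobut-1-en-1-yl]oxy}-6-(methoxymethoxy)-4-methylbenzoate | [N-]=[N+]=CC(=O)/C(CO[Si](C)(C)C(C)(C)C)=C/Oc1cc(C)cc(OCOC)c1C(=O)OC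
A6 | alternative 2 | methoxyacetylene (methoxyethyne) | COC#C
A7 | alternative 3 | methyl 2-hydroxy-6-[4-methoxy-2-(methoxymethoxy)-6-({[tri(propan-2-yl)silyl]oxy}methyl)phenoxy]-4-methylbenzoate | COC(=O)c1c(O)cc(C)cc1Oc1c(OCOC)cc(OC)cc1CO[Si](C(C)C)(C(C)C)C(C)C
A8 | alternative 3 | dimethyl 2-{1-[4-methoxy-2-(methoxymethoxy)-6-({[tri(propan-2-yl)silyl]oxy}methyl)phenoxy]-3-methylbut-2-en-1-ylidene}propanedioate | COC(=O)C(C(=O)OC)=C(Oc1c(OCOC)cc(OC)cc1CO[Si](C(C)C)(C(C)C)C(C)C)C=C(C)C
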